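## Structural features

The target is a 9-epi-drimane meroterpenoid. It has a trans-fused decalin (ring A = C1–C5 and C10, gem-dimethyl on C4; ring B = C5–C10, the only alkene at C7=C8, methyl on C8) whose C9 carries the methylene C11, and C11 is bonded to C1′ of a benzene ring with oxygen on C2′, C3′, C5′ and C6′ and hydrogen only on C4′. O5′ is a hydrogen sulfate; O3′ is the same position, because rotation about C11–C1′ exchanges the two halves of the arene. The three stereocentres are contiguous: C5 (S, H α) and C10 (S, CH3 β) form the trans ring fusion, and C9 (R) has its hydrogen β and the C11 arm α, axial and trans to the angular methyl, which is the opposite of the C9 configuration of drimenol-type chiral-pool material. Fragile are the electron-rich tetraol (air oxidation to the hydroxyquinone), the aryl sulfate monoester (acid-labile), the C7=C8 alkene (acid gives the C8 cation, which a flanking phenol oxygen can capture) and the thermodynamically disfavoured axial group on C9. The real difficulty is to form the C9–C11 bond on the α-face with control of absolute configuration, and to place four oxygens on the arene without an arene oxidation or a global deprotection next to the alkene, followed by a single sulfation. The key step exploits that the ring C1′–C6′, at the quinone level, is the enol form of a cyclohexanetetraone that is symmetric about the C1′–C4′ axis; it divides into a 1,2-diketone chain C1′–C2′(=O)–C3′(=O)–C4′ (C1′ attached to C11) and an oxalyl unit C5′–C6′. Two names need care: diketone 20 is a pentane-2,3-dione whose C5 is C11 and is bonded to C9 of the 11-nor-drimene, and quinone 23 carries the drim-7-en-11-yl group directly on C1′; counting a further methylene into either name gives a carbon the target does not have.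

## Logic of the disconnections

25 to 24. The O5′–S bond is cut first because the sulfate monoester is the most labile group and must come last. This removes the charge and the acid sensitivity from every earlier intermediate. The forward step must sulfate one of the two equivalent unhindered hydroxyls (O3′/O5′) once, leave the hindered O2′/O6′ alone and exclude oxygen.

24 to 23. No skeletal bond is cut; the two O–H bonds of the para pair are removed formally, taking the arene to the dihydroxyquinone. 23 is the air-stable form and is the oxidation level that the ring construction delivers. The forward step needs a reductant that does not touch C7=C8.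

23 to 20 and 21. The bonds C4′–C5′ and C1′–C6′ are cut, which opens the six-membered ring along its symmetry axis. All six ring carbons and all four oxygens then come from a 1,2-diketone and a two-carbon diester, with no arene oxidation and no ether cleavage. The forward step must acylate both α-carbons of 20, close a six-membered ring and outrun self-condensation of 20.

20 to 19. The C2′=O and C3′=O bonds are traced back to the C2′≡C3′ triple bond. The alkyne is an inert carrier of the diketone oxidation level through the organometallic steps. The forward oxidation must distinguish the alkyne from C7=C8.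

19 to 18 to 14, 15. The C7–H bond is traced to a C7–O triflate and the C9–C11 bond is cut. C9 is the β-carbon of enone 14, so the chain enters as a nucleophile on the open α-face, anti to the angular methyl, which is exactly the 9-epi arrangement; trapping the enolate on oxygen fixes the later alkene at C7=C8. The forward step demands 1,4- over 1,2-addition at a hindered β-carbon, efficient O-triflation, and a triflate reduction that spares the alkyne.

14 to 13 to 11 to 9. The C8=C9 π-bond, the C5–H and C6–H bonds and the C8–C12 bond are removed in turn. In 9 only C8 carries acidic hydrogens, so the methyl is placed without a regiochemical question, and dissolving-metal reduction sets the trans fusion. The forward demands are axial protonation at C5 and dehydrogenation towards C8–C9 instead of C5–C6.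

9 to 8 to 5, 6. The C5=C6 bond (aldol condensation) and the C7–C8 bond (cross-metathesis, with C7=O from the C–B bond) are cut. This turns an allyl group into the 3-oxobutyl arm with the carbonyl position fixed by boron. The forward demands are metathesis next to a quaternary carbon and aldol closure onto a ketone flanked by two quaternary carbons.

5 to 4 to 1, 2. The C9–C10 bond is cut, then the enol carbonate C–O bond. This is the only catalyst-controlled stereocentre; C5 and C9 are relayed from it. The forward step must give high enantioselectivity at a fully substituted enolate carbon with the correct ligand enantiomer.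

## Other disconnections considered

Alternative 1: The cut runs through C4–C5 and C9–C10 and opens both carbocycles to the acyclic (2Z,6E)-farnesyl arene A2, which already carries the arene on C11 as its tetramethyl ether. In the forward step a chiral Lewis-acid-assisted Brønsted acid of the tin halide–binaphthol ether type protonates the terminal alkene, rings A and B close in one cationic cascade and the C8 cation loses H7 to give A1; the 2Z geometry puts the C11 arm axial, i.e. α.
- In its favour: two rings and all three stereocentres arise in one catalyst-controlled step, the decalin needs no redox adjustment, and from A1 only ceric oxidation, hydrolysis of two ether groups, reduction and sulfation remain. On step economy it is clearly the better plan.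
- Against it here: a Z-trisubstituted alkene must cyclise through a more strained arrangement and can isomerise under the acid, so both enantioselectivity and C9 fidelity are less secure. The termination is not programmed: the C8 cation may also lose a proton from C9 or C12 or be captured by an ortho-methoxy oxygen in a six-membered closure. Four basic methoxy groups can sequester the Lewis acid, A2 needs a geometrically pure Z-allylic coupling, and the methyl ethers must later be removed oxidatively beside C7=C8.
- Comparison: on structure it reaches the arylated skeleton directly, whereas the chosen plan never exposes an electron-rich arene to acid or to demethylation. On mechanism it stakes everything on one cascade with several exits, whereas the chosen plan fixes the alkene position (triflate reduction) and the C9 face (angular methyl) in separate polar steps. The tetraol and sulfation end game is the same in both, so they are equal there.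

Alternative 2: The cut is C7–C8 and C9–C10, i.e. ring B by a [4+2] cycloaddition of the silyl enol ether diene A4 (C10=C5–C6=C7) with the aryl propenyl ketone A5 across C8=C9, aroyl group endo, giving A3.
- In its favour: it is convergent, the arene and C11 arrive in one piece, and the quaternary C10 and C9 are formed together with the aroyl group α, trans to the angular methyl. In convergence and in setting the C9/C10 relationship in one step it is the equal of, or better than, the chosen plan; the C6 enol ether also gives a handle for equilibrating C5 to the trans fusion.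
- Against it here: the diene terminus C10 is fully substituted inside a 2,6,6-trimethylcyclohexene and resists the s-cis geometry, and the dienophile is β-substituted with a di-ortho-substituted aroyl group twisted out of conjugation, so low reactivity is expected on both partners. There is no obvious two-point binding for an enantioselective catalyst. A3 is at the wrong oxidation level in three places: the C6 oxygen must go, C8 is saturated and C7=C8 has to be introduced regioselectively, and the C11 ketone must become a methylene next to an alkene and an electron-rich arene.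
- Comparison: structurally it gains the arene early but pays with C6, C8 and C11 corrections; mechanistically it is a stereospecific pericyclic step against the chosen stepwise polar relay; in step count the corrections are expected to consume what the convergence saves.

Alternative 3: The cut is C1–C10 and C4–C5, i.e. ring A by a [4+2] cycloaddition of diene A7 onto one methyl-bearing double bond of quinone A8 under a chiral oxazaborolidinium Lewis acid, giving the cis-fused ene-dione A6, whose C5 can afterwards be epimerised.
- In its favour: two commodity starting materials and one catalytic enantioselective step give a decalin with the quaternary C10, the C8 methyl and C7=C8 already in place, and C5 is α to the C6 carbonyl so the trans fusion is reachable by equilibration. As an entry to an enantioenriched ring-B-functionalised decalin it is far shorter than steps 1–7 of the chosen plan and is the better plan on that point.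
- Against it here: the diene has a cis-methyl on its reacting terminus and resists the s-cis geometry. More seriously, the step leaves C9 as a carbonyl. Turning it into C9(H) with the α-carbon arm needs addition of a carbon nucleophile to a neopentyl ketone and then removal of the tertiary hydroxyl with hydrogen delivered to the hindered β-face without moving C7=C8. The C6 oxygen must also be removed and C2=C3 saturated selectively.
- Comparison: in the chosen plan C9 is the β-carbon of enone 14, so the angular methyl that obstructs the C9 problem in A6 is what solves it. The ring-forming events are comparably reliable catalytic asymmetric C–C bond formations. Overall step economy is not expected to be better once C6, C9 and C2=C3 are corrected.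

Key step: step 11

Remarks before the steps.
- Numbering: drimane numbers are used for the decalin (methyls on C4, C8, C10; C11 is the benzylic methylene) and primed numbers for the oxygenated ring (C1′ bears C11, C4′ bears H). β is the face of the C10 methyl.
- Assumption: the target is handled as its pyridinium or sodium sulfate and converted into the free hydrogen sulfate of the SMILES only in the last operation.
- Absolute configuration enters once, at C10 in step 2. The (R)-ligand is specified from the usual sense of induction of this ligand class; the configuration of 5 is to be confirmed before scale-up and the other ligand enantiomer used if it proves reversed.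

Step 1
Reactants: 1 2,2,6-trimethylcyclohexanone; 2 allyl chloroformate
Product: 4 allyl 2,6,6-trimethylcyclohex-1-en-1-yl carbonate, via lithium enolate 3 (not isolated)
Conditions: LiN(SiMe3)2, THF, −78 °C; then 2, −78 → 0 °C
Reagents that add atoms: none
Why: C6 is the only enolisable carbon, and the hindered tetrasubstituted lithium enolate reacts with the hard chloroformate on oxygen (enol carbonate formation).

Step 2
Reactants: 4 allyl 2,6,6-trimethylcyclohex-1-en-1-yl carbonate
Product: 5 (R)-2-allyl-2,6,6-trimethylcyclohexanone
Conditions: Pd2(dba)3 (2.5 mol%), (R)-t-Bu-PHOX (6 mol%), THF, 25 °C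
Reagents that add atoms: none
Why: Decarboxylative asymmetric allylic alkylation (Tsuji allylation): zerovalent palladium ionises the allyl carbonate, CO2 is lost, and the PHOX-bound allylpalladium enolate joins allyl to one face of the fully substituted enolate carbon, setting C10 as (R), the future 10β-methyl centre.

Step 3
Reactants: 5 (R)-2-allyl-2,6,6-trimethylcyclohexanone; 6 4,4,5,5-tetramethyl-2-(prop-1-en-2-yl)-1,3,2-dioxaborolane
Product: 8 (R)-2,2,6-trimethyl-6-(3-oxobutyl)cyclohexanone, via alkenyl boronate 7 (not isolated)
Conditions: second-generation Grubbs catalyst (5 mol%), 6 (3 equiv), CH2Cl2, 40 °C; then 30% H2O2, aq. NaOH, THF, 0 °C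
Reagents that add atoms: hydrogen peroxide, OO
Why: Olefin cross-metathesis of the terminal alkene with the 1,1-disubstituted vinyl boronate places boron on the carbon that becomes C7, and oxidation of the C–B bond gives the enol and hence the methyl ketone, so the carbonyl position is fixed by boron and not by Wacker regiochemistry.

Step 4
Reactants: 8 (R)-2,2,6-trimethyl-6-(3-oxobutyl)cyclohexanone
Product: 9 (R)-4a,8,8-trimethyl-4,4a,5,6,7,8-hexahydronaphthalen-2(3H)-one
Conditions: KOH, xylenes, 110 °C, Dean–Stark
Reagents that add atoms: none
Why: Intramolecular aldol condensation (ring closure of a Robinson annulation): the C5 ketone cannot enolise and only the methyl carbon C6 reaches it through a six-membered transition state, so one enone forms; forcing conditions answer the two quaternary carbons flanking C5.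

Step 5
Reactants: 9 (R)-4a,8,8-trimethyl-4,4a,5,6,7,8-hexahydronaphthalen-2(3H)-one
Product: 11 (4aR)-3,4a,8,8-tetramethyl-4,4a,5,6,7,8-hexahydronaphthalen-2(3H)-one (C3 epimers), via lithium dienolate 10 (not isolated)
Conditions: LiN(i-Pr)2, THF, −78 °C; then MeI, −78 → 0 °C
Reagents that add atoms: iodomethane, CI
Why: Kinetic α′-deprotonation and SN2 methylation; C8 holds the only acidic hydrogens because both γ-carbons (C4, C10) are quaternary, and the C8 configuration is irrelevant since C8 becomes trigonal in step 7.

Step 6
Reactants: 11 (4aR)-3,4a,8,8-tetramethyl-4,4a,5,6,7,8-hexahydronaphthalen-2(3H)-one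
Product: 13 (4aR,8aS)-3,4a,8,8-tetramethyloctahydronaphthalen-2(1H)-one (C3 epimers), via lithium enolate 12 (not isolated)
Conditions: Li, NH3(l), THF, t-BuOH (1 equiv), −78 °C; then NH4Cl
Reagents that add atoms: none
Why: Dissolving-metal conjugate reduction (Birch-type): the β-carbanion at C5 is protonated axially on the α-face, anti to the axial methyls on C10 and C4, which sets C5 (S) and the trans fusion by substrate control; the enolate survives until the quench, so the ketone is not reduced further.

Step 7
Reactants: 13 (4aR,8aS)-3,4a,8,8-tetramethyloctahydronaphthalen-2(1H)-one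
Product: 14 (4aR,8aS)-3,4a,8,8-tetramethyl-4a,5,6,7,8,8a-hexahydronaphthalen-2(1H)-one
Conditions: IBX (1.5 equiv), DMSO/toluene, 70 °C
Reagents that add atoms: none
Why: IBX dehydrogenation of a ketone through its more substituted enol (C7=C8) removes hydrogen from C9; the C6 side is the less substituted enol and its axial hydrogen is shielded by the C4 and C10 methyls.

Step 8
Reactants: 14 (4aR,8aS)-3,4a,8,8-tetramethyl-4a,5,6,7,8,8a-hexahydronaphthalen-2(1H)-one; 15 5-bromopent-2-yne
Product: 18 (4S,4aS,8aS)-3,4a,8,8-tetramethyl-4-(pent-3-yn-1-yl)-1,4,4a,5,6,7,8,8a-octahydronaphthalen-2-yl trifluoromethanesulfonate, via pent-3-ynylmagnesium bromide 16 (not isolated), via bromomagnesium enolate 17 (not isolated)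
Conditions: 15, Mg, THF, 25 °C; CuBr·SMe2 (20 mol%), 14, THF, −40 → −20 °C; then N-(5-chloropyridin-2-yl)bis(trifluoromethanesulfonyl)imide, −78 → 25 °C
Reagents that add atoms: N-(5-chloropyridin-2-yl)bis(trifluoromethanesulfonyl)imide, FC(F)(F)S(=O)(=O)N(c1ccc(Cl)cn1)S(=O)(=O)C(F)(F)F
Why: Copper-catalysed conjugate addition of a Grignard reagent followed by O-triflation of the regiodefined enolate; the nucleophile adds axially to C9 on the α-face, anti to the 10β-methyl through a chair-like enolate (the same facial preference as 1α-alkylation of steroidal 1-en-3-ones), which sets the 9α side chain, and the triflate locks the double bond at C7=C8.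

Step 9
Reactants: 18 (4S,4aS,8aS)-3,4a,8,8-tetramethyl-4-(pent-3-yn-1-yl)-1,4,4a,5,6,7,8,8a-octahydronaphthalen-2-yl trifluoromethanesulfonate
Product: 19 (1R,4aS,8aS)-2,5,5,8a-tetramethyl-1-(pent-3-yn-1-yl)-1,4,4a,5,6,7,8,8a-octahydronaphthalene
Conditions: Pd(OAc)2 (5 mol%), PPh3 (10 mol%), n-Bu3N, HCO2H, DMF, 60 °C
Reagents that add atoms: none
Why: Palladium-catalysed formate reduction of an enol triflate: oxidative addition to zerovalent palladium, formate exchange, loss of CO2 and C–H reductive elimination replace OTf by H without moving the alkene; oxidative addition of the triflate should outpace any hydropalladation of the internal alkyne.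

Step 10
Reactants: 19 (1R,4aS,8aS)-2,5,5,8a-tetramethyl-1-(pent-3-yn-1-yl)-1,4,4a,5,6,7,8,8a-octahydronaphthalene
Product: 20 5-[(1R,4aS,8aS)-2,5,5,8a-tetramethyl-1,4,4a,5,6,7,8,8a-octahydronaphthalen-1-yl]pentane-2,3-dione
Conditions: PdBr2 (5 mol%), CuBr2 (10 mol%), O2 (1 atm), 1,4-dioxane/H2O, 60 °C
Reagents that add atoms: water, O; dioxygen, O=O
Why: Wacker-type oxidation of an internal alkyne to the 1,2-diketone (hydroxypalladation by divalent palladium, reoxidation through CuBr2 and O2); the linear alkyne binds palladium far better than the hindered trisubstituted C7=C8, which has no easy oxypalladation path.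

Step 11
Reactants: 20 5-[(1R,4aS,8aS)-2,5,5,8a-tetramethyl-1,4,4a,5,6,7,8,8a-octahydronaphthalen-1-yl]pentane-2,3-dione; 21 diethyl oxalate
Product: 23 2,5-dihydroxy-3-{[(1R,4aS,8aS)-2,5,5,8a-tetramethyl-1,4,4a,5,6,7,8,8a-octahydronaphthalen-1-yl]methyl}cyclohexa-2,5-diene-1,4-dione, via open-chain trioxo ester 22 (not isolated)
Conditions: NaOEt (4 equiv), 21 (4 equiv), EtOH/THF, 0 °C, slow addition of 20; then 60 °C; 1 M HCl
Reagents that add atoms: none
Why: Proposed new method: ethoxide reversibly deprotonates the methyl carbon C4′ of 20, the enolate is acylated by 21 (Claisen condensation) to give 22 as its stabilised enolate, and a second deprotonation at the methylene C1′, the only other enolisable carbon, lets C1′ attack the remaining ester carbon C6′ in a six-membered acyl substitution (Dieckmann-type, 6-(enolendo)-exo-trig), closing the cyclohexanetetraone that is the keto tautomer of 23. The closest known reaction types are the acylation of methyl ketones by dialkyl oxalates, the double oxalate condensation of dialkyl ketones to cyclopentane-1,2,4-triones and the base-mediated self-condensation of 2-oxo esters to 3,6-dialkyl-2,5-dihydroxybenzoquinones; new is the crossed version on a 1,2-diketone. Either order of the two acylations gives the same ring, so there is no regiochemical issue; no stereocentre is formed, and C9 is γ to C2′ and cannot epimerise. The driving force is the doubly vinylogous acidity of the product, whose dianion consumes two equivalents of base and draws the reversible Claisen, aldol and hemiketal equilibria towards the ring. The selectivity needed is crossed acylation over self-aldol of 20 and over a five-membered aldol closure of C1′ onto the C5′ ketone; the first is secured by keeping the stationary concentration of 20 low against excess 21 and base, the second by the reversibility of aldol addition against irreversible product deprotonation. No oxidation follows because the tetraone is already at the quinone level.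

Step 12
Reactants: 23 2,5-dihydroxy-3-{[(1R,4aS,8aS)-2,5,5,8a-tetramethyl-1,4,4a,5,6,7,8,8a-octahydronaphthalen-1-yl]methyl}cyclohexa-2,5-diene-1,4-dione
Product: 24 3-{[(1R,4aS,8aS)-2,5,5,8a-tetramethyl-1,4,4a,5,6,7,8,8a-octahydronaphthalen-1-yl]methyl}benzene-1,2,4,5-tetrol
Conditions: Na2S2O4, THF/H2O (degassed), 25 °C, Ar; used at once
Reagents that add atoms: none
Why: Dithionite reduction of a quinone to the hydroquinone by two single-electron transfers; the isolated alkene is inert, and the tetraol is kept under argon because it reverts to 23 in air.

Step 13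
Reactants: 24 3-{[(1R,4aS,8aS)-2,5,5,8a-tetramethyl-1,4,4a,5,6,7,8,8a-octahydronaphthalen-1-yl]methyl}benzene-1,2,4,5-tetrol
Product: 25 2,4,5-trihydroxy-3-{[(1R,4aS,8aS)-2,5,5,8a-tetramethyl-1,4,4a,5,6,7,8,8a-octahydronaphthalen-1-yl]methyl}phenyl hydrogen sulfate
Conditions: SO3·pyridine (1.05 equiv), pyridine/DMF, 0 °C, Ar; then Dowex 50 (H+ form), MeOH/H2O, 0 °C
Reagents that add atoms: sulfur trioxide pyridine complex, [O-]S(=O)(=O)[n+]1ccccc1
Why: O-Sulfation of a phenol by an SO3–amine complex; O3′ and O5′ are equivalent and less hindered than O2′ and O6′, which flank the bulky C11 arm, and one equivalent of reagent together with the deactivating first sulfate should limit bis-sulfation.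

Compound list

1 | 2,2,6-trimethylcyclohexanone (racemic) | CC1CCCC(C)(C)C1=O | starting material
2 | allyl chloroformate | C=CCOC(=O)Cl | starting material
3 | lithium 2,6,6-trimethylcyclohex-1-en-1-olate | [Li]OC1=C(C)CCCC1(C)C | intermediate (not isolated)
4 | allyl 2,6,6-trimethylcyclohex-1-en-1-yl carbonate | C=CCOC(=O)OC1=C(C)CCCC1(C)C | intermediate
5 | (R)-2-allyl-2,6,6-trimethylcyclohexanone | C=CC[C@@]1(C)CCCC(C)(C)C1=O | intermediate
6 | 4,4,5,5-tetramethyl-2-(prop-1-en-2-yl)-1,3,2-dioxaborolane | CC(=C)B1OC(C)(C)C(C)(C)O1 | starting material
7 | (R)-2,2,6-trimethyl-6-[3-(4,4,5,5-tetramethyl-1,3,2-dioxaborolan-2-yl)but-2-en-1-yl]cyclohexanone (E/Z mixture) | CC(=CC[C@@]1(C)CCCC(C)(C)C1=O)B2OC(C)(C)C(C)(C)O2 | intermediate (not isolated)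
8 | (R)-2,2,6-trimethyl-6-(3-oxobutyl)cyclohexanone | CC(=O)CC[C@@]1(C)CCCC(C)(C)C1=O | intermediate
9 | (R)-4a,8,8-trimethyl-4,4a,5,6,7,8-hexahydronaphthalen-2(3H)-one (11,12-dinor-drim-5-en-7-one, 10β-CH3) | O=C1C=C2C(C)(C)CCC[C@]2(C)CC1 | intermediate
10 | lithium cross-conjugated dienolate of 9 (O–Li on C7, C7=C8 and C5=C6) | [Li]OC1=CC[C@@]2(C)CCCC(C)(C)C2=C1 | intermediate (not isolated)
11 | (4aR)-3,4a,8,8-tetramethyl-4,4a,5,6,7,8-hexahydronaphthalen-2(3H)-one (11-nor-drim-5-en-7-one, C8 epimers) | O=C1C=C2C(C)(C)CCC[C@]2(C)CC1C | intermediate
12 | lithium C6=C7 enolate of 13 | CC1C[C@@]2(C)CCCC(C)(C)[C@@H]2C=C1O[Li] | intermediate (not isolated)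
13 | (4aR,8aS)-3,4a,8,8-tetramethyloctahydronaphthalen-2(1H)-one (trans-fused, 5α-H, 10β-CH3, C8 epimers) | CC1C[C@@]2(C)CCCC(C)(C)[C@@H]2CC1=O | intermediate
14 | (4aR,8aS)-3,4a,8,8-tetramethyl-4a,5,6,7,8,8a-hexahydronaphthalen-2(1H)-one (11-nor-drim-8-en-7-one) | CC1=C[C@@]2(C)CCCC(C)(C)[C@@H]2CC1=O | intermediate
15 | 5-bromopent-2-yne | CC#CCCBr | starting material
16 | pent-3-yn-1-ylmagnesium bromide | CC#CCC[Mg]Br | intermediate (not isolated)
17 | bromomagnesium C7=C8 enolate of 9α-(pent-3-yn-1-yl)-11-nor-driman-7-one | CC1=C(O[Mg]Br)C[C@H]2C(C)(C)CCC[C@]2(C)[C@@H]1CCC#CC | intermediate (not isolated)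
18 | (4S,4aS,8aS)-3,4a,8,8-tetramethyl-4-(pent-3-yn-1-yl)-1,4,4a,5,6,7,8,8a-octahydronaphthalen-2-yl trifluoromethanesulfonate (9α side chain, 9β-H) | CC1=C(OS(=O)(=O)C(F)(F)F)C[C@H]2C(C)(C)CCC[C@]2(C)[C@@H]1CCC#CC | intermediate
19 | (1R,4aS,8aS)-2,5,5,8a-tetramethyl-1-(pent-3-yn-1-yl)-1,4,4a,5,6,7,8,8a-octahydronaphthalene | CC1=CC[C@H]2C(C)(C)CCC[C@]2(C)[C@@H]1CCC#CC | intermediate
20 | 5-[(1R,4aS,8aS)-2,5,5,8a-tetramethyl-1,4,4a,5,6,7,8,8a-octahydronaphthalen-1-yl]pentane-2,3-dione | CC1=CC[C@H]2C(C)(C)CCC[C@]2(C)[C@@H]1CCC(=O)C(C)=O | intermediate
21 | diethyl oxalate | CCOC(=O)C(=O)OCC | starting material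
22 | ethyl 2,4,5-trioxo-7-[(1R,4aS,8aS)-2,5,5,8a-tetramethyl-1,4,4a,5,6,7,8,8a-octahydronaphthalen-1-yl]heptanoate (present as its sodium enolate) | CC1=CC[C@H]2C(C)(C)CCC[C@]2(C)[C@@H]1CCC(=O)C(=O)CC(=O)C(=O)OCC | intermediate (not isolated)
23 | 2,5-dihydroxy-3-{[(1R,4aS,8aS)-2,5,5,8a-tetramethyl-1,4,4a,5,6,7,8,8a-octahydronaphthalen-1-yl]methyl}cyclohexa-2,5-diene-1,4-dione | CC1=CC[C@H]2C(C)(C)CCC[C@]2(C)[C@@H]1CC1=C(O)C(=O)C=C(O)C1=O | intermediate
24 | 3-{[(1R,4aS,8aS)-2,5,5,8a-tetramethyl-1,4,4a,5,6,7,8,8a-octahydronaphthalen-1-yl]methyl}benzene-1,2,4,5-tetrol | CC1=CC[C@H]2C(C)(C)CCC[C@]2(C)[C@@H]1Cc1c(O)c(O)cc(O)c1O | intermediate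
25 | 2,4,5-trihydroxy-3-{[(1R,4aS,8aS)-2,5,5,8a-tetramethyl-1,4,4a,5,6,7,8,8a-octahydronaphthalen-1-yl]methyl}phenyl hydrogen sulfate | CC1=CC[C@H]2C(C)(C)CCC[C@]2(C)[C@@H]1Cc1c(O)c(O)cc(OS(=O)(=O)O)c1O | target

Total step count: 13. Longest linear sequence: 13 steps, from 1 to 25; 2, 6, 15 and 21 enter as purchased reagents.

Least certain steps

Step 11, the key step and the one marked as a proposed new method. Most likely to go wrong is self-condensation of the enolisable 1,2-diketone (aldol oligomerisation) outrunning the crossed acylation, or the sequence stalling at the open-chain stage or diverting into a five-membered aldol closure, because the ring-closing acylation needs a second deprotonation of an already anionic intermediate. The fallback uses known chemistry, sets out from 14 and rejoins at 23. Purchased 1,2,4,5-tetramethoxybenzene is chloromethylated (paraformaldehyde, HCl; Blanc reaction) to 3-(chloromethyl)-1,2,4,5-tetramethoxybenzene F1, which with Mg gives (2,3,5,6-tetramethoxybenzyl)magnesium chloride F2. CuBr·SMe2-catalysed conjugate addition of F2 to 14 and O-triflation as in step 8 give the aryl-bearing enol triflate F3. Formate reduction as in step 9 gives the tetramethoxyarene F4 (the same compound as A1). (NH4)2Ce(NO3)6 in aqueous acetonitrile oxidises it to the 2,5-dimethoxy-1,4-benzoquinone F5, and hydrolysis of the two vinylogous ester groups (aqueous NaOH, then acid) gives 23.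

Step 10. Most likely to go wrong is attack of divalent palladium on the C7=C8 alkene (allylic C–H activation, isomerisation) or arrest after a single hydration, because a dialkyl alkyne is a slow substrate for this oxidation. The fallback builds the diketone by C–C bond formation, sets out from 14 and rejoins at 20. The Grignard reagent from purchased 2-(2-bromoethyl)-1,3-dioxane, [2-(1,3-dioxan-2-yl)ethyl]magnesium bromide F6, is added to 14 under the conditions of step 8 to give the acetal enol triflate F7, which is reduced as in step 9 to the acetal F8. Mild aqueous acid frees the aldehyde F9, 1-ethoxyvinyllithium adds to give the enol ether carbinol F10, dilute acid converts it into the acyloin F11, and Swern oxidation gives 20.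

Step 13. Most likely to go wrong is insufficient discrimination between the hindered and unhindered hydroxyls, a second sulfation, re-oxidation of the tetraol by traces of air, or loss of the sulfate during acidification. The fallback sets out from 24 and rejoins at 25. 2,2,2-Trichloroethyl chlorosulfate with a hindered amine base gives the neutral aryl trichloroethyl sulfate F12, which can be separated on silica from regioisomeric and doubly sulfated material. Zn and HCO2NH4 in methanol then remove the trichloroethyl group, and the salt is protonated as in step 13 to give 25.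

Step 8. Most likely to go wrong is 1,2-addition or simple enolisation in place of 1,4-addition at the β-carbon next to the quaternary C10, or sluggish O-triflation of the magnesium enolate; partial reduction of the alkyne in step 9 is a related concern. The fallback sets out from 14, rejoins at 19 and bypasses 18 and step 9. Luche reduction (NaBH4, CeCl3·7H2O) gives the 7β-allylic alcohol F13 by axial hydride delivery, and esterification with picolinic acid gives the picolinate F14. Reaction of F14 with 16 and CuBr·SMe2 effects anti-SN2′ substitution: the pentynyl group enters C9 on the α-face, anti to the 7β leaving group and to the angular methyl, while the double bond moves to C7=C8, giving 19.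

Step 3. Most likely to go wrong is slow cross-metathesis between an allyl group on a quaternary carbon and a 1,1-disubstituted partner, with homodimerisation of 5 competing. The fallback sets out from 5 and rejoins at 8. Hydroboration with 9-BBN and oxidative work-up give the primary alcohol F15, and Dess–Martin oxidation gives the aldehyde F16. MeMgBr adds to the aldehyde only, the ring ketone being flanked by two quaternary carbons, to give the secondary alcohol F17, and a second Dess–Martin oxidation gives 8.

Further compounds

F1 | step 11 | 3-(chloromethyl)-1,2,4,5-tetramethoxybenzene | ClCc1c(OC)c(OC)cc(OC)c1OC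
F2 | step 11 | (2,3,5,6-tetramethoxybenzyl)magnesium chloride | Cl[Mg]Cc1c(OC)c(OC)cc(OC)c1OC
F3 | step 11 | (4S,4aS,8aS)-3,4a,8,8-tetramethyl-4-[(2,3,5,6-tetramethoxyphenyl)methyl]-1,4,4a,5,6,7,8,8a-octahydronaphthalen-2-yl trifluoromethanesulfonate | CC1=C(OS(=O)(=O)C(F)(F)F)C[C@H]2C(C)(C)CCC[C@]2(C)[C@@H]1Cc1c(OC)c(OC)cc(OC)c1OC
F4 | step 11 | 1,2,4,5-tetramethoxy-3-{[(1R,4aS,8aS)-2,5,5,8a-tetramethyl-1,4,4a,5,6,7,8,8a-octahydronaphthalen-1-yl]methyl}benzene | CC1=CC[C@H]2C(C)(C)CCC[C@]2(C)[C@@H]1Cc1c(OC)c(OC)cc(OC)c1OC
F5 | step 11 | 2,5-dimethoxy-3-{[(1R,4aS,8aS)-2,5,5,8a-tetramethyl-1,4,4a,5,6,7,8,8a-octahydronaphthalen-1-yl]methyl}cyclohexa-2,5-diene-1,4-dione | CC1=CC[C@H]2C(C)(C)CCC[C@]2(C)[C@@H]1CC1=C(OC)C(=O)C=C(OC)C1=O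
F6 | step 10 | [2-(1,3-dioxan-2-yl)ethyl]magnesium bromide | Br[Mg]CCC1OCCCO1
F7 | step 10 | (4S,4aS,8aS)-4-[2-(1,3-dioxan-2-yl)ethyl]-3,4a,8,8-tetramethyl-1,4,4a,5,6,7,8,8a-octahydronaphthalen-2-yl trifluoromethanesulfonate | CC1=C(OS(=O)(=O)C(F)(F)F)C[C@H]2C(C)(C)CCC[C@]2(C)[C@@H]1CCC3OCCCO3
F8 | step 10 | 2-{2-[(1R,4aS,8aS)-2,5,5,8a-tetramethyl-1,4,4a,5,6,7,8,8a-octahydronaphthalen-1-yl]ethyl}-1,3-dioxane | CC1=CC[C@H]2C(C)(C)CCC[C@]2(C)[C@@H]1CCC3OCCCO3
F9 | step 10 | 3-[(1R,4aS,8aS)-2,5,5,8a-tetramethyl-1,4,4a,5,6,7,8,8a-octahydronaphthalen-1-yl]propanal | CC1=CC[C@H]2C(C)(C)CCC[C@]2(C)[C@@H]1CCC=O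
F10 | step 10 | 2-ethoxy-5-[(1R,4aS,8aS)-2,5,5,8a-tetramethyl-1,4,4a,5,6,7,8,8a-octahydronaphthalen-1-yl]pent-1-en-3-ol (carbinol epimers) | CC1=CC[C@H]2C(C)(C)CCC[C@]2(C)[C@@H]1CCC(O)C(=C)OCC
F11 | step 10 | 3-hydroxy-5-[(1R,4aS,8aS)-2,5,5,8a-tetramethyl-1,4,4a,5,6,7,8,8a-octahydronaphthalen-1-yl]pentan-2-one (carbinol epimers) | CC1=CC[C@H]2C(C)(C)CCC[C@]2(C)[C@@H]1CCC(O)C(C)=O
F12 | step 13 | 2,2,2-trichloroethyl 2,4,5-trihydroxy-3-{[(1R,4aS,8aS)-2,5,5,8a-tetramethyl-1,4,4a,5,6,7,8,8a-octahydronaphthalen-1-yl]methyl}phenyl sulfate | CC1=CC[C@H]2C(C)(C)CCC[C@]2(C)[C@@H]1Cc1c(O)c(O)cc(OS(=O)(=O)OCC(Cl)(Cl)Cl)c1O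
F13 | step 8 | 11-nor-drim-8-en-7β-ol (5α-H, 10β-CH3) | CC1=C[C@@]2(C)CCCC(C)(C)[C@@H]2C[C@@H]1O
F14 | step 8 | 11-nor-drim-8-en-7β-yl pyridine-2-carboxylate | CC1=C[C@@]2(C)CCCC(C)(C)[C@@H]2C[C@@H]1OC(=O)c3ccccn3
F15 | step 3 | (R)-2-(3-hydroxypropyl)-2,6,6-trimethylcyclohexanone | OCCC[C@@]1(C)CCCC(C)(C)C1=O
F16 | step 3 | (R)-3-(1,3,3-trimethyl-2-oxocyclohexyl)propanal | O=CCC[C@@]1(C)CCCC(C)(C)C1=O
F17 | step 3 | (R)-2-(3-hydroxybutyl)-2,6,6-trimethylcyclohexanone (carbinol epimers) | CC(O)CC[C@@]1(C)CCCC(C)(C)C1=O
A1 | alternative 1 | 1,2,4,5-tetramethoxy-3-{[(1R,4aS,8aS)-2,5,5,8a-tetramethyl-1,4,4a,5,6,7,8,8a-octahydronaphthalen-1-yl]methyl}benzene | CC1=CC[C@H]2C(C)(C)CCC[C@]2(C)[C@@H]1Cc1c(OC)c(OC)cc(OC)c1OC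
A2 | alternative 1 | 1,2,4,5-tetramethoxy-3-[(2Z,6E)-3,7,11-trimethyldodeca-2,6,10-trien-1-yl]benzene | CC(C)=CCC/C(C)=C/CC/C(C)=C\Cc1c(OC)c(OC)cc(OC)c1OC
A3 | alternative 2 | endo adduct: 6-(tert-butyldimethylsilyloxy)-11-(2,3,5,6-tetramethoxyphenyl)drim-5-en-11-one (8β-CH3, 9α-aroyl, 10β-CH3) | C[C@H]1CC(O[Si](C)(C)C(C)(C)C)=C2C(C)(C)CCC[C@]2(C)[C@@H]1C(=O)c1c(OC)c(OC)cc(OC)c1OC
A4 | alternative 2 | tert-butyl(dimethyl){[1-(2,6,6-trimethylcyclohex-1-en-1-yl)ethenyl]oxy}silane | C=C(O[Si](C)(C)C(C)(C)C)C1=C(C)CCCC1(C)C
A5 | alternative 2 | (E)-1-(2,3,5,6-tetramethoxyphenyl)but-2-en-1-one | C/C=C/C(=O)c1c(OC)c(OC)cc(OC)c1OC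
A6 | alternative 3 | cis-fused 2,5,5,8a-tetramethyl-4a,5,8,8a-tetrahydronaphthalene-1,4-dione (5β-H, 10β-CH3) | CC1=CC(=O)[C@@H]2C(C)(C)C=CC[C@]2(C)C1=O
A7 | alternative 3 | 4-methylpenta-1,3-diene | CC(C)=CC=C
A8 | alternative 3 | 2,6-dimethyl-1,4-benzoquinone | CC1=CC(=O)C=C(C)C1=O
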